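The dione ring (C1, C2, C3, C4, C4a, C8a; naphthalenedione numbering) is treated as the one-carbon homologue of an indane-1,3-dione ring from which C2, the carbon carrying the terpene CH2, is missing. The key step inserts C2, delivered as the zinc carbenoid of the complete C16 side-chain gem-diiodide, between the methyl-bearing carbon and the more electrophilic carbonyl of a 2-methylindane-1,3-dione; iodination–elimination gives the 2,3-dialkylnaphthoquinone. One operation expands the ring and joins both halves. It exploits the 1,4-dicarbonyl pattern C1/C4 and the electronic difference between these carbonyls (only C4 is conjugated with the C5 and C7 oxygens). Enantioselective nucleophilic epoxidation and anti opening by chloride at C3 then set C2 and C3.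

Key step: step 10

Remark: in the target, C2 carries OH and the side-chain CH2, C3 carries Cl and CH3, and the C4 carbonyl is peri to the C5 hydroxyl; the (2S,3R) configuration has OH and Cl trans. The side chain is (4E)-5,9-dimethyl-2-(propan-2-ylidene)deca-4,8-dien-1-yl, called "the side chain" below.

Step 1
Reactants: 1 triethyl phosphonoacetate; 2 geranyl bromide
Product: 3 ethyl (4E)-2-(diethoxyphosphoryl)-5,9-dimethyldeca-4,8-dienoate
Conditions: NaH, THF/DMF, 0 °C → rt (1 in slight excess)
Reagents that add atoms: none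
Why: C-alkylation of the sodium phosphonoacetate by the primary allylic bromide (SN2) should leave the E alkene untouched, and the excess of 1 suppresses dialkylation.

Step 2
Reactants: 3 ethyl (4E)-2-(diethoxyphosphoryl)-5,9-dimethyldeca-4,8-dienoate
Product: 4 ethyl (4E)-5,9-dimethyl-2-(propan-2-ylidene)deca-4,8-dienoate
Conditions: NaH, THF, 0 °C; acetone (excess), reflux
Reagents that add atoms: acetone CC(C)=O
Why: Horner–Wadsworth–Emmons olefination of the α-substituted phosphonate with a symmetric ketone should give the tetrasubstituted acrylate with no E/Z question.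

Step 3
Reactants: 4 ethyl (4E)-5,9-dimethyl-2-(propan-2-ylidene)deca-4,8-dienoate
Product: 5 (4E)-5,9-dimethyl-2-(propan-2-ylidene)deca-4,8-dien-1-ol
Conditions: i-Bu2AlH, CH2Cl2, −78 → 0 °C; Rochelle salt work-up
Reagents that add atoms: none
Why: 1,2-reduction of the conjugated ester by i-Bu2AlH should give the allylic alcohol without touching the isolated alkenes.

Step 4
Reactants: 5 (4E)-5,9-dimethyl-2-(propan-2-ylidene)deca-4,8-dien-1-ol
Product: 6 (5E)-3-(bromomethyl)-2,6,10-trimethylundeca-2,5,9-triene
Conditions: CBr4, PPh3, CH2Cl2, 0 °C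
Reagents that add atoms: tetrabromomethane BrC(Br)(Br)Br
Why: Appel bromination of the primary allylic alcohol proceeds by SN2 on the alkoxyphosphonium ion, and the fully substituted γ-carbon should block SN2′.

Step 5
Reactants: 6 (5E)-3-(bromomethyl)-2,6,10-trimethylundeca-2,5,9-triene
Product: 7 (5E)-3-(2,2-diiodoethyl)-2,6,10-trimethylundeca-2,5,9-triene
Conditions: NaN(SiMe3)2, CH2I2, THF/Et2O, −78 °C, dark; then 6, −78 °C → rt
Reagents that add atoms: diiodomethane ICI
Why: SN2 alkylation of diiodomethylsodium by an allylic bromide is the standard entry to 1,1-diiodoalkanes, the precursors of substituted zinc carbenoids.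

Step 6
Reactants: 8 methyl 3,5-dimethoxybenzoate
Product: 9 methyl 3,5-dimethoxy-2-propanoylbenzoate
Conditions: EtCOCl, SnCl4, CH2Cl2, 0 °C → rt
Reagents that add atoms: propanoyl chloride CCC(Cl)=O
Why: Friedel–Crafts acylation should go to C2, which is ortho to one methoxy group and para to the other, because C4 between the two methoxy groups is shielded.

Step 7
Reactants: 9 methyl 3,5-dimethoxy-2-propanoylbenzoate
Product: 10 methyl 3,5-dihydroxy-2-propanoylbenzoate
Conditions: BBr3, CH2Cl2, −78 → 0 °C; aqueous work-up
Reagents that add atoms: none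
Why: Lewis-acid cleavage of the aryl methyl ethers, both activated by the ortho/para ketone, should proceed below the temperature at which the methyl ester is attacked.

Step 8
Reactants: 10 methyl 3,5-dihydroxy-2-propanoylbenzoate
Product: 11 methyl 3,5-bis(methoxymethoxy)-2-propanoylbenzoate
Conditions: MOMCl, i-Pr2NEt, DMF, 0 → 50 °C
Reagents that add atoms: chloromethyl methyl ether COCCl
Why: O-alkylation of both phenols as MOM acetals (stable to base, zinc reagents and alkaline peroxide) with an amine base avoids premature Claisen closure.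

Step 9
Reactants: 11 methyl 3,5-bis(methoxymethoxy)-2-propanoylbenzoate
Product: 12 4,6-bis(methoxymethoxy)-2-methyl-1H-indene-1,3(2H)-dione
Conditions: NaH, THF, 0 °C → rt; then AcOH
Reagents that add atoms: none
Why: Intramolecular Claisen (Dieckmann-type) condensation of the ketone enolate onto the ortho ester closes the five-membered 1,3-dione (5-exo-trig), driven by formation of the stabilised dione enolate.

Step 10
Reactants: 12 4,6-bis(methoxymethoxy)-2-methyl-1H-indene-1,3(2H)-dione; 7 (5E)-3-(2,2-diiodoethyl)-2,6,10-trimethylundeca-2,5,9-triene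
Product: 16 2-[(4E)-5,9-dimethyl-2-(propan-2-ylidene)deca-4,8-dien-1-yl]-5,7-bis(methoxymethoxy)-3-methylnaphthalene-1,4-dione, via zinc carbenoid 13 (not isolated), via ring-expanded zinc enolate 14 (not isolated), via iodo diketone 15 (not isolated)
Conditions: Et2Zn (2.2 equiv), 7 (1.1 equiv), CH2Cl2, 0 °C → rt; then I2, 0 °C; then DBU, rt
Reagents that add atoms: none
Why: Zercher-type zinc-carbenoid homologation of a 1,3-dicarbonyl, run as a ring expansion and finished by iodination–elimination: the zinc enolate of 12 is C-alkylated at its methyl-bearing carbon (future C3) by carbenoid 13, the new C–Zn bond closes 3-exo-trig onto the neighbouring carbonyl (a fleeting cyclopropanolate stage) and the old ring bond breaks, so that the carbenoid carbon (future C2) ends between C1 and C3 in enolate 14. The closest known reactions are the zinc-carbenoid chain extension of β-keto esters and β-diketones with substituted carbenoids from 1,1-diiodoalkanes and the one-carbon ring expansion of cyclic β-keto esters. No ring is closed end to end: the six-membered ring arises from the five-membered one by insertion, and the only closure is the transient three-membered 3-exo-trig step. The C2 stereocentre of 14 and 15 is uncontrolled and is erased when DBU eliminates HI from 15 to the C2=C3 bond of 16, so no stereocontrol is needed. The selectivity needed is insertion next to the C1 carbonyl and not next to C4: C1 is meta to both aryl oxygens and the more electrophilic ketone, whereas C4 is a vinylogous-ester-type carbonyl whose enolate oxygen holds zinc in a chelate with the peri OMOM group. The chain alkenes should be spared because only a slight excess of carbenoid is used and zinc enolates trap it much faster than unactivated trisubstituted alkenes do.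

Step 11
Reactants: 16 2-(side chain)-5,7-bis(methoxymethoxy)-3-methylnaphthalene-1,4-dione
Product: 17 (2R,3S)-2,3-epoxy-2-(side chain)-5,7-bis(methoxymethoxy)-3-methyl-2,3-dihydronaphthalene-1,4-dione
Conditions: 30% H2O2, LiOH (cat.), N-(9-anthracenylmethyl)quininium or -quinidinium chloride (10 mol%, the one that gives the drawn configuration), toluene/H2O, −10 °C
Reagents that add atoms: hydrogen peroxide OO
Why: Weitz–Scheffer nucleophilic epoxidation under chiral phase-transfer catalysis attacks only the electron-poor C2=C3 bond, sets both stereocentres together by suprafacial oxygen transfer, and the chiral ammonium ion pair should select the face giving the (2R,3S)-epoxide (whichever of the two pseudo-enantiomeric salts shows this sense in a screen is taken).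

Step 12
Reactants: 17 (2R,3S)-2,3-epoxide
Product: 18 (2S,3R)-3-chloro-2-(side chain)-2-hydroxy-5,7-bis(methoxymethoxy)-3-methyl-2,3-dihydronaphthalene-1,4-dione
Conditions: MgCl2 (anhydrous), THF/MeCN, 0 °C → rt; aq. NH4Cl
Reagents that add atoms: magnesium chloride [Mg+2].[Cl-].[Cl-]
Why: Chelation-assisted chloride opening of an α,β-epoxy ketone: divalent magnesium held between the C4 carbonyl and the C5 OMOM oxygen activates the C3–O bond, and chloride should attack the less hindered methyl-bearing C3 from the face opposite the oxygen (inversion at C3, C2 untouched), giving the trans chlorohydrin with (2S,3R) configuration.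

Step 13
Reactants: 18 (2S,3R)-bis-MOM chlorohydrin
Product: 19 (2S,3R)-3-chloro-2-[(4E)-5,9-dimethyl-2-(propan-2-ylidene)deca-4,8-dien-1-yl]-2,5,7-trihydroxy-3-methyl-2,3-dihydronaphthalene-1,4-dione
Conditions: ZnBr2, n-PrSH, CH2Cl2, 0 °C
Reagents that add atoms: none
Why: Lewis acid/thiol acetal exchange cleaves aryl MOM ethers under nearly neutral conditions that should leave the tertiary chloride, the α-ketol and the three chain alkenes untouched.

Compound list
1 | triethyl phosphonoacetate | CCOC(=O)CP(=O)(OCC)OCC | starting material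
2 | geranyl bromide, (2E)-1-bromo-3,7-dimethylocta-2,6-diene | CC(C)=CCC/C(C)=C/CBr | starting material
3 | ethyl (4E)-2-(diethoxyphosphoryl)-5,9-dimethyldeca-4,8-dienoate | CC(C)=CCC/C(C)=C/CC(C(=O)OCC)P(=O)(OCC)OCC | intermediate
4 | ethyl (4E)-5,9-dimethyl-2-(propan-2-ylidene)deca-4,8-dienoate | CC(C)=CCC/C(C)=C/CC(C(=O)OCC)=C(C)C | intermediate
5 | (4E)-5,9-dimethyl-2-(propan-2-ylidene)deca-4,8-dien-1-ol | CC(C)=CCC/C(C)=C/CC(CO)=C(C)C | intermediate
6 | (5E)-3-(bromomethyl)-2,6,10-trimethylundeca-2,5,9-triene | CC(C)=CCC/C(C)=C/CC(CBr)=C(C)C | intermediate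
7 | (5E)-3-(2,2-diiodoethyl)-2,6,10-trimethylundeca-2,5,9-triene | CC(C)=CCC/C(C)=C/CC(CC(I)I)=C(C)C | intermediate
8 | methyl 3,5-dimethoxybenzoate | COC(=O)c1cc(OC)cc(OC)c1 | starting material
9 | methyl 3,5-dimethoxy-2-propanoylbenzoate | CCC(=O)c1c(OC)cc(OC)cc1C(=O)OC | intermediate
10 | methyl 3,5-dihydroxy-2-propanoylbenzoate | CCC(=O)c1c(O)cc(O)cc1C(=O)OC | intermediate
11 | methyl 3,5-bis(methoxymethoxy)-2-propanoylbenzoate | CCC(=O)c1c(OCOC)cc(OCOC)cc1C(=O)OC | intermediate
12 | 4,6-bis(methoxymethoxy)-2-methyl-1H-indene-1,3(2H)-dione | CC1C(=O)c2cc(OCOC)cc(OCOC)c2C1=O | intermediate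
13 | ethyl[(5E)-1-iodo-6,10-dimethyl-3-(propan-2-ylidene)undeca-5,9-dien-1-yl]zinc (zinc carbenoid) | CC[Zn]C(I)CC(=C(C)C)C/C=C(\C)CCC=C(C)C | intermediate
14 | ethylzinc C4-enolate of 2-(side chain)-5,7-bis(methoxymethoxy)-3-methyl-2,3-dihydronaphthalene-1,4-dione (C2 not controlled) | CC[Zn]OC1=C(C)C(CC(=C(C)C)C/C=C(\C)CCC=C(C)C)C(=O)c2cc(OCOC)cc(OCOC)c12 | intermediate
15 | 3-iodo-2-(side chain)-5,7-bis(methoxymethoxy)-3-methyl-2,3-dihydronaphthalene-1,4-dione (C2, C3 not controlled) | CC1(I)C(CC(=C(C)C)C/C=C(\C)CCC=C(C)C)C(=O)c2cc(OCOC)cc(OCOC)c2C1=O | intermediate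
16 | 2-[(4E)-5,9-dimethyl-2-(propan-2-ylidene)deca-4,8-dien-1-yl]-5,7-bis(methoxymethoxy)-3-methylnaphthalene-1,4-dione | CC(C)=CCC/C(C)=C/CC(CC1=C(C)C(=O)c2c(OCOC)cc(OCOC)cc2C1=O)=C(C)C | intermediate
17 | (2R,3S)-2,3-epoxy-2-[(4E)-5,9-dimethyl-2-(propan-2-ylidene)deca-4,8-dien-1-yl]-5,7-bis(methoxymethoxy)-3-methyl-2,3-dihydronaphthalene-1,4-dione | CC(C)=CCC/C(C)=C/CC(C[C@@]12O[C@]1(C)C(=O)c3c(OCOC)cc(OCOC)cc3C2=O)=C(C)C | intermediate
18 | (2S,3R)-3-chloro-2-[(4E)-5,9-dimethyl-2-(propan-2-ylidene)deca-4,8-dien-1-yl]-2-hydroxy-5,7-bis(methoxymethoxy)-3-methyl-2,3-dihydronaphthalene-1,4-dione | CC(C)=CCC/C(C)=C/CC(C[C@]1(O)C(=O)c2cc(OCOC)cc(OCOC)c2C(=O)[C@]1(C)Cl)=C(C)C | intermediate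
19 | (2S,3R)-3-chloro-2-[(4E)-5,9-dimethyl-2-(propan-2-ylidene)deca-4,8-dien-1-yl]-2,5,7-trihydroxy-3-methyl-2,3-dihydronaphthalene-1,4-dione | CC(C)=CCC/C(C)=C/CC(C[C@]1(O)C(=O)c2cc(O)cc(O)c2C(=O)[C@]1(C)Cl)=C(C)C | target

Total step count: 13. Longest linear sequence: 9 steps (steps 1–5, then 10–13).

Steps most likely to fail

1. Step 10. The branched carbenoid may alkylate the hindered, strongly stabilised enolate too slowly, so that carbenoid decomposition (1,2-hydride shift), cyclopropanation of chain alkenes or loss of the C1/C4 selectivity takes over. The fallback separates ring expansion and chain attachment and sets out from 12 and 6. Compound 12 is ring-expanded with the parent carbenoid (Et2Zn, CH2I2, CH2Cl2) to 6,8-bis(methoxymethoxy)-2-methyl-2,3-dihydronaphthalene-1,4-dione F1, which is oxidised (MnO2) to 6,8-bis(methoxymethoxy)-2-methylnaphthalene-1,4-dione F2. Bromide 6 and Bu3SnLi give tributyl[(4E)-5,9-dimethyl-2-(propan-2-ylidene)deca-4,8-dien-1-yl]stannane F3. Allylation of F2 by F3 with BF3·OEt2 at −78 °C (the quinone allylation used for vitamin K: addition at the carbonyl next to the free ring CH, then [3,3] shift) gives 2-(side chain)-5,7-bis(methoxymethoxy)-3-methylnaphthalene-1,4-diol F4, and Ag2O oxidation comes back to the route at 16.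

2. Step 12. Chloride may enter at C2 instead of C3, or the Lewis acid may trigger a 1,2-acyl shift of the epoxy diketone (ring contraction to a 2-acylindanedione) or premature acetal loss. The fallback sets out from 17. Luche reduction (NaBH4, CeCl3·7H2O, MeOH, −78 °C) of the more electrophilic C1 carbonyl gives the C1 carbinol of epoxide 17 F5 (either C1 epimer serves). C3 is then the only epoxide carbon α to a carbonyl, so LiCl/AcOH in THF should open it there to the C1 carbinol of chlorohydrin 18 F6. Dess–Martin oxidation of the secondary benzylic alcohol comes back to the route at 18.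

3. Step 11. The two faces of the nearly symmetric 2,3-dialkylquinone may be poorly discriminated by the chiral ion pair, and the tetrasubstituted alkene may react sluggishly at low temperature. The fallback sets out from 16. Epoxidation without catalyst control (H2O2, Na2CO3, aqueous EtOH) gives 17 together with its enantiomer, the (2S,3R)-epoxide F7; the two are separated by preparative HPLC on a chiral stationary phase, and the route is rejoined at 17.

Further compounds
F1 | step 10 | 6,8-bis(methoxymethoxy)-2-methyl-2,3-dihydronaphthalene-1,4-dione | CC1CC(=O)c2cc(OCOC)cc(OCOC)c2C1=O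
F2 | step 10 | 6,8-bis(methoxymethoxy)-2-methylnaphthalene-1,4-dione | CC1=CC(=O)c2cc(OCOC)cc(OCOC)c2C1=O
F3 | step 10 | tributyl[(4E)-5,9-dimethyl-2-(propan-2-ylidene)deca-4,8-dien-1-yl]stannane | CCCC[Sn](CCCC)(CCCC)CC(=C(C)C)C/C=C(\C)CCC=C(C)C
F4 | step 10 | 2-[(4E)-5,9-dimethyl-2-(propan-2-ylidene)deca-4,8-dien-1-yl]-5,7-bis(methoxymethoxy)-3-methylnaphthalene-1,4-diol | CC(C)=CCC/C(C)=C/CC(Cc1c(C)c(O)c2c(OCOC)cc(OCOC)cc2c1O)=C(C)C
F5 | step 12 | C1 carbinol of epoxide 17 (C1 ketone reduced, C1 configuration not controlled) | CC(C)=CCC/C(C)=C/CC(C[C@@]12O[C@]1(C)C(=O)c3c(OCOC)cc(OCOC)cc3C2O)=C(C)C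
F6 | step 12 | C1 carbinol of chlorohydrin 18 (chloro diol, C1 configuration not controlled) | CC(C)=CCC/C(C)=C/CC(C[C@]1(O)C(O)c2cc(OCOC)cc(OCOC)c2C(=O)[C@]1(C)Cl)=C(C)C
F7 | step 11 | (2S,3R)-2,3-epoxy-2-[(4E)-5,9-dimethyl-2-(propan-2-ylidene)deca-4,8-dien-1-yl]-5,7-bis(methoxymethoxy)-3-methyl-2,3-dihydronaphthalene-1,4-dione (enantiomer of 17) | CC(C)=CCC/C(C)=C/CC(C[C@]12O[C@@]1(C)C(=O)c3c(OCOC)cc(OCOC)cc3C2=O)=C(C)C
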